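3.42 min⁻¹ against 0.156 min⁻¹: these are my readings for the fall of the substrate and the later fall of the first product in the oak run, each taken as a pseudo-first-order decay with the gas held. The flask asked about is that same flask.

| setting | oak | flask |
|---|---|---|
| substrate | 0.50 mM | 0.50 mM |
| gas | 0.024 mM (held) | 0.024 mM (held) |
| remark | the very flask that is asked about, followed so far |  |
| time |  | 25 min |

- oak (time / min: first product / %, substrate / %): 0.250: 41.9, 49.3; 0.833: 66.4, 6.7; 3.00: 53.4, 0; 10.0: 17.9, 0.3

(scatter of a reading: 1 percentage point)

- time up to 25 min at which first product stands highest
- the amount of first product, in percent of the substrate charged, at that time

- the numbers in the tables scatter by 1 percentage point (one standard deviation)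
- at the start none of the gas is in solution

I run the oak flask slowly. At the start none of the gas is in solution, and by 0.250 min the substrate reads 49.3% and the first product 41.9%, so these two readings leave 8.80% of the charge in neither. In the middle the substrate falls faster than the first product, so the first product climbs to 66.4% at 0.833 min. By 3.00 min the substrate reads 0% and the first product 53.4%, and at 10.0 min the first product reads 17.9%. Carrying that fall back to the start gives 85.3%. A loss-free series of two such steps has a larger amplitude, so I reckon that 81.4% of the charge goes through the first product. I carry the loss ratio, the part of the charge lost beside the first product per part passed through it: 0.228. My series then peaks at 0.945 min with 70.2%.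

The forecast says 1 min and 68%, lower than my height, as the early reading, in its words, “lies about 3 points under the model”.

The flask peaks at 0.957 min with 67.8%, and its side product, which counts as two in its percentage, already stands at 20.5% then and at 22.0% at 25.0 min. My loss ratio, itself a reading from the oak run, reckons 18.6% of the charge in this flask as lost beside the first product.

    gas ⇌ partner, rate k1*(csat - [partner]) (kL = 6.92 s⁻¹)
    partner + first product → double product + released group (k = 106 L mol⁻¹ s⁻¹)
    substrate + partner → first product + released group (k = 2050 L mol⁻¹ s⁻¹)
    substrate + first product → side product (k = 29.6 L mol⁻¹ s⁻¹)

For the neighbour with 2.0 mM of substrate, all else held, I assume that the loss ratio scales with the charge, to 0.913, and with my peak time kept as an estimate this gives 47.7% lost and a peak of 45.1%. That flask computes to a peak of 40.6% and 54.3% side product at 25.0 min.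

The numbers in the tables come from a simulation with made-up constants; scatter was added.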